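**Assumption:** the SMILES holds no stereocentre and no defined axis, so the target is treated as achiral (rotamers about the bond between the two flavone units interconvert) and no stereocontrolling step is needed.

**Naming:** unit 1 is the 5-hydroxy-7-methoxy-2-(4-methoxyphenyl)chromone joined through its C3; unit 2 is the apigenin part joined through its C6.

## Retrosynthetic overview

1. Target ⇒ protected biflavone with two benzyl ethers on unit 2 and a 5-OMe on unit 1; one BCl3 operation removes all three.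
2. Ring C of unit 1 ⇒ O1–C8a bond: the enolate oxygen of a 2-aryl-1,3-diketone displaces an ortho-methoxy group of a 2,4,6-trimethoxybenzoyl ring (key C–O ring closure).
3. Diketone ⇒ deoxybenzoin + 4-methoxybenzoyl chloride (C-aroylation in the same flask); deoxybenzoin ⇒ 6-iodoflavone + 2',4',6'-trimethoxyacetophenone (ketone α-arylation, the bond between the units).
4. 6-Iodoflavone ⇒ apigenin (7,4'-di-O-benzylation, then 5-OH-directed iodination at C6).
5. Ring order: all rings of unit 2 come intact in apigenin, rings A and B of unit 1 come as arenes, and ring C of unit 1 is the only ring made, last.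

## Route

Step 1
Reactants: 1 apigenin (5,7-dihydroxy-2-(4-hydroxyphenyl)-4H-chromen-4-one)
Product: 2 7-(benzyloxy)-2-[4-(benzyloxy)phenyl]-5-hydroxy-4H-chromen-4-one
Conditions: BnBr (2.2 equiv), K2CO3 (2.5 equiv), DMF, 25 °C
Reagents that add atoms: benzyl bromide, BrCc1ccccc1
Why: Williamson etherification, in which the acidic 7-OH and 4'-OH are alkylated while the 5-OH, hydrogen-bonded to the C4 carbonyl, stays free under K2CO3 at room temperature.

Step 2
Reactants: 2 7-(benzyloxy)-2-[4-(benzyloxy)phenyl]-5-hydroxy-4H-chromen-4-one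
Product: 3 7-(benzyloxy)-2-[4-(benzyloxy)phenyl]-5-hydroxy-6-iodo-4H-chromen-4-one
Conditions: BnMe3N+ ICl2− (1.1 equiv), CaCO3, CH2Cl2–MeOH, 25 °C
Reagents that add atoms: benzyltrimethylammonium dichloroiodate, C[N+](C)(C)Cc1ccccc1.Cl[I-]Cl
Why: Electrophilic aromatic iodination in which the free chelated 5-OH directs the iodine to its only open ortho position, C6 of ring A, the established outcome for 5-hydroxy-7-alkoxyflavones with this reagent.

Step 3
Reactants: 3 7-(benzyloxy)-2-[4-(benzyloxy)phenyl]-5-hydroxy-6-iodo-4H-chromen-4-one; 4 1-(2,4,6-trimethoxyphenyl)ethan-1-one (1.5 equiv)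
Product: 5 7-(benzyloxy)-2-[4-(benzyloxy)phenyl]-5-hydroxy-6-[2-oxo-2-(2,4,6-trimethoxyphenyl)ethyl]-4H-chromen-4-one
Conditions: Pd2(dba)3 (2.5 mol %), XPhos (6 mol %), NaOtBu (3.5 equiv), toluene, 80 °C; NH4Cl work-up
Reagents that add atoms: none
Why: Palladium-catalysed ketone α-arylation (Buchwald–Hartwig type), with oxidative addition of the C–I bond to zerovalent palladium, exchange of iodide on divalent palladium for the sodium enolate of 4 (which cannot self-condense because two ortho-methoxy groups shield its carbonyl) and reductive elimination, the bulky biarylphosphine allowing the di-ortho-substituted iodide to couple once while the 5-OH rides through as its phenoxide.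

Step 4
Reactants: 5 7-(benzyloxy)-2-[4-(benzyloxy)phenyl]-5-hydroxy-6-[2-oxo-2-(2,4,6-trimethoxyphenyl)ethyl]-4H-chromen-4-one; 6 4-methoxybenzoyl chloride (1.1 equiv)
Product: 8 7-(benzyloxy)-2-[4-(benzyloxy)phenyl]-6-[5,7-dimethoxy-2-(4-methoxyphenyl)-4-oxo-4H-chromen-3-yl]-5-hydroxy-4H-chromen-4-one, via triaryl 1,3-diketone 7 (not isolated)
Conditions: LiN(SiMe3)2 (3.3 equiv), THF, −78 °C; 6, −78 to 0 °C; then Cs2CO3 (3 equiv), DMSO, 120 °C (THF distilled off); NH4Cl work-up
Reagents that add atoms: none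
Why: Proposed new method: the lithium enolate of 5 is C-aroylated by 6 (Claisen-type acylation of a polyanion) to the enolate of 7, and after exchange of lithium for cesium in DMSO the non-chelated 1,3-diketonate turns its anisoyl-side oxygen onto C2' of the 2,4,6-trimethoxybenzoyl ring, where intramolecular nucleophilic aromatic substitution (addition–elimination through a Meisenheimer intermediate stabilised by the ortho carbonyl) expels methoxide and forms the O1–C8a bond of ring C in an irreversible six-membered closure, while the 5-phenoxide of unit 2 deactivates its own ring against attack at C7; the closest known reactions are the base-induced cyclisation of 2-hydroxy-2'-methoxybenzophenones to xanthones with loss of methanol and the fluoride-displacing closure of 1-(2-fluoroaryl)-1,3-diketones to chromones, neither shown for a methoxy leaving group and a diketonate oxygen on the way to a 2,3-diarylchromone.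

Step 5
Reactants: 8 7-(benzyloxy)-2-[4-(benzyloxy)phenyl]-6-[5,7-dimethoxy-2-(4-methoxyphenyl)-4-oxo-4H-chromen-3-yl]-5-hydroxy-4H-chromen-4-one
Product: 9 5,7-dihydroxy-6-[5-hydroxy-7-methoxy-2-(4-methoxyphenyl)-4-oxo-4H-chromen-3-yl]-2-(4-hydroxyphenyl)-4H-chromen-4-one
Conditions: BCl3 (8 equiv), C6HMe5 (6 equiv), CH2Cl2, −78 to 20 °C; then MeOH, aq HCl
Reagents that add atoms: none
Why: Lewis-acid ether cleavage, in which BCl3 with pentamethylbenzene as benzyl-cation scavenger removes both benzyl ethers in the cold and, on warming, the boron chelate between the C4 carbonyl and the peri 5-OMe of unit 1 delivers chloride to that methyl group only, so the non-chelated 7-OMe and 4'-OMe survive.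

## Compound list

1 | apigenin, 5,7-dihydroxy-2-(4-hydroxyphenyl)-4H-chromen-4-one | O=c1cc(-c2ccc(O)cc2)oc2cc(O)cc(O)c12 | starting material
2 | 7-(benzyloxy)-2-[4-(benzyloxy)phenyl]-5-hydroxy-4H-chromen-4-one | O=c1cc(-c2ccc(OCc3ccccc3)cc2)oc2cc(OCc3ccccc3)cc(O)c12 | intermediate
3 | 7-(benzyloxy)-2-[4-(benzyloxy)phenyl]-5-hydroxy-6-iodo-4H-chromen-4-one | O=c1cc(-c2ccc(OCc3ccccc3)cc2)oc2cc(OCc3ccccc3)c(I)c(O)c12 | intermediate
4 | 1-(2,4,6-trimethoxyphenyl)ethan-1-one (2',4',6'-trimethoxyacetophenone) | CC(=O)c1c(OC)cc(OC)cc1OC | starting material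
5 | 7-(benzyloxy)-2-[4-(benzyloxy)phenyl]-5-hydroxy-6-[2-oxo-2-(2,4,6-trimethoxyphenyl)ethyl]-4H-chromen-4-one | O=c1cc(-c2ccc(OCc3ccccc3)cc2)oc2cc(OCc3ccccc3)c(CC(=O)c3c(OC)cc(OC)cc3OC)c(O)c12 | intermediate
6 | 4-methoxybenzoyl chloride | COc1ccc(cc1)C(Cl)=O | starting material
7 | 2-{7-(benzyloxy)-2-[4-(benzyloxy)phenyl]-5-hydroxy-4-oxo-4H-chromen-6-yl}-1-(4-methoxyphenyl)-3-(2,4,6-trimethoxyphenyl)propane-1,3-dione (triaryl 1,3-diketone, present in the flask as its enolate) | O=c1cc(-c2ccc(OCc3ccccc3)cc2)oc2cc(OCc3ccccc3)c(C(C(=O)c3ccc(OC)cc3)C(=O)c3c(OC)cc(OC)cc3OC)c(O)c12 | intermediate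
8 | 7-(benzyloxy)-2-[4-(benzyloxy)phenyl]-6-[5,7-dimethoxy-2-(4-methoxyphenyl)-4-oxo-4H-chromen-3-yl]-5-hydroxy-4H-chromen-4-one | COc1ccc(-c2oc3cc(OC)cc(OC)c3c(=O)c2-c2c(OCc3ccccc3)cc3oc(-c4ccc(OCc5ccccc5)cc4)cc(=O)c3c2O)cc1 | intermediate
9 | 5,7-dihydroxy-6-[5-hydroxy-7-methoxy-2-(4-methoxyphenyl)-4-oxo-4H-chromen-3-yl]-2-(4-hydroxyphenyl)-4H-chromen-4-one | COc1ccc(-c2oc3cc(OC)cc(O)c3c(=O)c2-c2c(O)cc3oc(-c4ccc(O)cc4)cc(=O)c3c2O)cc1 | target

## Step count and risks

Total steps: 5. Longest linear sequence: 5 (1 → 2 → 3 → 5 → 8 → 9).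

The three steps most likely to fail:

**Step 4 (the proposed new ring closure).** The hindered enolate may be acylated on oxygen, the methoxide displacement on the electron-rich ring may be slow, and the diketone may suffer retro-Claisen cleavage. The fallback uses known chemistry, sets out from 5 and comes back to the route at 8. MgI2·OEt2 in toluene at 80 °C cleaves one ortho-methoxy group chelated to the ketone and gives the phenol 7-(benzyloxy)-2-[4-(benzyloxy)phenyl]-5-hydroxy-6-[2-(2-hydroxy-4,6-dimethoxyphenyl)-2-oxoethyl]-4H-chromen-4-one F3. Compound 6 with pyridine and DMAP in CH2Cl2 at 0 °C acylates this less hindered phenol to the ester 2-({7-(benzyloxy)-2-[4-(benzyloxy)phenyl]-5-hydroxy-4-oxo-4H-chromen-6-yl}acetyl)-3,5-dimethoxyphenyl 4-methoxybenzoate F4. KOH in pyridine at 50 °C moves the aroyl group to carbon (Baker–Venkataraman rearrangement) and gives the diketone 2-{7-(benzyloxy)-2-[4-(benzyloxy)phenyl]-5-hydroxy-4-oxo-4H-chromen-6-yl}-1-(2-hydroxy-4,6-dimethoxyphenyl)-3-(4-methoxyphenyl)propane-1,3-dione F5. Catalytic p-TsOH in toluene at 60 °C then closes and dehydrates F5 to 8; the acid is kept mild so that the neighbouring 5-OH of unit 2 does not close a furan ring.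

**Step 3 (α-arylation).** The iodide is electron-rich, flanked by two oxygen substituents and carries an ortho phenoxide, so oxidative addition may be slow and loss of iodine may compete. The fallback reverses the polarity of the coupling, sets out from 3 and 4 and comes back at 5. Bis(pinacolato)diboron, PdCl2(dppf) and KOAc in dioxane at 90 °C turn 3 into the boronate 7-(benzyloxy)-2-[4-(benzyloxy)phenyl]-5-hydroxy-6-(4,4,5,5-tetramethyl-1,3,2-dioxaborolan-2-yl)-4H-chromen-4-one F1. CuBr2 in EtOAc–CHCl3 at reflux brominates the methyl group of 4 to 2-bromo-1-(2,4,6-trimethoxyphenyl)ethan-1-one F2. Suzuki–Miyaura coupling of F1 with F2 (Pd(PPh3)4, K3PO4, THF–H2O, 60 °C) gives 5.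

**Step 5 (global deprotection).** Over-long exposure could cleave the 7-OMe or 4'-OMe, benzyl cations could alkylate the electron-rich rings, or the 5-OMe could survive. The fallback separates the two events, sets out from 8 and comes back at 9. Hydrogenolysis (H2, palladium on carbon, THF–EtOAc, 25 °C) removes the benzyl groups and gives 6-[5,7-dimethoxy-2-(4-methoxyphenyl)-4-oxo-4H-chromen-3-yl]-5,7-dihydroxy-2-(4-hydroxyphenyl)-4H-chromen-4-one F6. BCl3 (3 equiv) in CH2Cl2 at 0 °C then cleaves only the chelated 5-OMe and gives 9.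

## Further compounds

F1 | step 3 | 7-(benzyloxy)-2-[4-(benzyloxy)phenyl]-5-hydroxy-6-(4,4,5,5-tetramethyl-1,3,2-dioxaborolan-2-yl)-4H-chromen-4-one | O=c1cc(-c2ccc(OCc3ccccc3)cc2)oc2cc(OCc3ccccc3)c(B3OC(C)(C)C(C)(C)O3)c(O)c12
F2 | step 3 | 2-bromo-1-(2,4,6-trimethoxyphenyl)ethan-1-one | COc1cc(OC)c(C(=O)CBr)c(OC)c1
F3 | step 4 | 7-(benzyloxy)-2-[4-(benzyloxy)phenyl]-5-hydroxy-6-[2-(2-hydroxy-4,6-dimethoxyphenyl)-2-oxoethyl]-4H-chromen-4-one | O=c1cc(-c2ccc(OCc3ccccc3)cc2)oc2cc(OCc3ccccc3)c(CC(=O)c3c(O)cc(OC)cc3OC)c(O)c12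
F4 | step 4 | 2-({7-(benzyloxy)-2-[4-(benzyloxy)phenyl]-5-hydroxy-4-oxo-4H-chromen-6-yl}acetyl)-3,5-dimethoxyphenyl 4-methoxybenzoate | O=c1cc(-c2ccc(OCc3ccccc3)cc2)oc2cc(OCc3ccccc3)c(CC(=O)c3c(OC(=O)c4ccc(OC)cc4)cc(OC)cc3OC)c(O)c12
F5 | step 4 | 2-{7-(benzyloxy)-2-[4-(benzyloxy)phenyl]-5-hydroxy-4-oxo-4H-chromen-6-yl}-1-(2-hydroxy-4,6-dimethoxyphenyl)-3-(4-methoxyphenyl)propane-1,3-dione | O=c1cc(-c2ccc(OCc3ccccc3)cc2)oc2cc(OCc3ccccc3)c(C(C(=O)c3ccc(OC)cc3)C(=O)c3c(O)cc(OC)cc3OC)c(O)c12
F6 | step 5 | 6-[5,7-dimethoxy-2-(4-methoxyphenyl)-4-oxo-4H-chromen-3-yl]-5,7-dihydroxy-2-(4-hydroxyphenyl)-4H-chromen-4-one | COc1ccc(-c2oc3cc(OC)cc(OC)c3c(=O)c2-c2c(O)cc3oc(-c4ccc(O)cc4)cc(=O)c3c2O)cc1
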